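## Structural features

The target is pentacyclic. Ring A is aromatic (C6 OMe, C8 OH); ring B holds the C9 ketone, the C10 methylene and the C4a=C10a double bond; ring C is a cross-conjugated 2-methoxy-3-amino-enone (C1 carbonyl, C2 OMe, C3 N) that ends in the quaternary carbon C4 (Me, O). C3–N and C4–O are tied together by the aminal carbon C2', so an oxazolidine (N, C3, C4, O, C2') is fused to ring C along C3–C4 and to a pyrrolidine along N–C2'. There are two stereocentres, C4 (R) and C2' (S), 1,3-related across the aminal oxygen. C2' is a reversible N,O-acetal centre and should follow C4 (pyrrolidine CH2 on the face away from the C4 methyl), so only C4 needs asymmetric synthesis. Fragile points are the N,O-acetal, the electron-rich rings A and B, the C9/C10 keto–enol pair, and above all the C4–O bond: C4 is tertiary, benzylic to C4a and para to the C9 oxygen, and ionisation followed by proton loss would aromatise ring C. The real difficulty is C4 itself, a fully substituted, oxygen-bearing bay-region carbon (peri to C5–H) that must be made as one enantiomer, together with telling the C8 oxygen from the C6 methyl ether. The key step uses the fact that the C1 carbonyl and the C4 carbinol sit para on ring C, on the two carbons (C10a, C4a) of one edge of the naphthalene formed by rings A and B; this is the pattern left when an oxygen-bridged cycloadduct of a naphtho-fused silyloxyfuran collapses.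

## Logic of the disconnections

28 ⇒ 25. The N–C2' and O–C2' bonds and the two benzyl ethers are cut. C2' is at the aldehyde oxidation level between two heteroatoms, so it opens to an acetal-masked aminoaldehyde chain on N. Two rings and one stereocentre disappear. The forward step must remove the benzyl groups before the aminal exists (its C4–O bond is benzylic) and must close the aminal in weak acid only.

25 ⇒ 22 + 23. The C3–N bond is cut. A vinylogous amide is the product of amine conjugate addition to an enone followed by dehydrogenation. This removes all nitrogen and four carbons. The forward step needs addition at a hindered β-carbon next to quaternary C4 and an oxidant that spares the electron-rich naphthalene.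

22 ⇒ 19. The C2=C3 double bond is removed. Only C2 can enolise, so regiochemistry is not an issue; the forward step must avoid Lewis and protic acid because of C4–OH.

19 ⇒ 16. The C2–acyl bond is restored. The acyl group is the handle that lets the dienophile bind a chiral metal complex at two points. The forward step must cleave the imide without a C4 alkoxide adding to C1 (retro-Claisen opening of C1–C2).

16 ⇒ 14 + 13. C3–C4 and C1–C2 are cut (key step). Ring C, the quaternary carbinol and the C1 ketone fall back to a planar, achiral furan and a three-carbon acrylimide. The forward step needs regio-, endo- and face control.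

14 ⇒ 8, and 13 ⇒ 10 + 11 ⇒ 9. The O–Si bond and the N–acyl bond are cut; both are routine enolate silylation and N-acylation.

8 ⇒ 7 ⇒ 6. The benzyl ethers are removed and the C8 oxygen is returned to its methyl ether. Benzyl ethers are chosen over an isopropylidene ketal on the C8/C9 oxygens, because a peri-diol ketal needs acid strong enough to ionise C4–O at the end, whereas benzyl ethers leave under neutral hydrogenolysis. The forward demethylation relies on the free C9–OH to deliver boron to the peri methoxy group.

6 ⇒ 5. The C4–O lactone bond is cut back to a C4–H bond of an ethyl group. C4 is benzylic and para to the free C9–OH, the one position a quinone oxidant activates through the quinone methide. A naphthoate with C4a–H was rejected: metalation would go to C10 (between the carboxyl and the C9 oxygen) and electrophiles would attack ring A. The C4 carbon is therefore built in from the start.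

5 ⇒ 3 ⇒ 1 + 2. C9–C8a is cut (Friedel–Crafts acylation, both ortho positions of the aryl ring are equivalent), then C4a=C10a (Stobbe condensation). The ketone in place of an aldehyde delivers C4 and its methyl as the ethyl group. The forward steps must cope with alkene isomers of 3.

## Other disconnections considered

Alternative 1: The cut goes through C4a–C4b and C10–C10a and detaches all carbons of rings A and B from a tricyclic dienone A2, in which ring C already carries the N,O-acetal. Forward, an aryl cuprate (aryl Grignard reagent with CuBr·SMe2) would add to C4a and the C10a enolate would be trapped by a haloacetate to give A1.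
- In favour: it is convergent, C4 and C2' are settled early in a small molecule, and the two new centres of A1 are erased later, so their selectivity is irrelevant.
- Against: C4a is the β-carbon next to quaternary C4, so the addition is neopentyl-like; the aminal must survive organocopper and Lewis acid; after A1 the route still needs ester cleavage, Friedel–Crafts closure of ring B, re-introduction of C4a=C10a and a late selective C8 demethylation on an acid-sensitive aminal; and A2 needs its own asymmetric synthesis.
- Comparison: both plans must make a bond to a carbon flanked by the quaternary centre (C4a–aryl there, C3–C4 here), but the cycloaddition creates the quaternary centre and ring C together. The alternative is the better plan on protecting groups (none on the naphthalene oxygens) and equal on C2' control; it is worse on step count after the key step and leaves the C4 problem to the synthesis of A2.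

Alternative 2: The cut is N–C2', made transannularly from an eight-membered N,O-ring A4 (C3–N–CH2–CH=CH–CH2–O–C4). Forward, RuHCl(CO)(PPh3)3 would move the alkene next to oxygen, acid would protonate the enol ether, and the ring NH would attack C2' across the ring to give A3.
- In favour: the aldehyde level at C2' is carried as a robust allyl ether, no free aminoaldehyde is handled, and the N–C2' closure is geometrically predisposed.
- Against: it needs O-allylation of the hindered, ionisable C4–OH, a ring-closing metathesis to a medium ring, and alkene migration towards O and not towards N; A3 still carries the isopropylidene ketal, whose removal needs acid that threatens C4–O.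
- Comparison: the alternative is equal on the origin of the C2' configuration (C4 decides in both) and better in that the aminal forms under anhydrous conditions. It is worse on step economy (four operations for what is one step here) and it does not address C4 or ring C at all.

Alternative 3: The cut is C9–C10 of ring B in a biaryl A6. Forward, LiN(i-Pr)2 directed by the diethylamide would deprotonate the C10 methyl group, and the benzylic anion would attack the amide to give phenanthrol A5.
- In favour: remote metalation is a dependable ring-B closure, it delivers the C9 oxygen as a free phenol, and the biaryl is made convergently by cross-coupling.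
- Against: ring C arrives fully aromatic with four methyl ethers; C4 would have to be turned from an aryl C–OMe into an sp3 carbinol bearing methyl, as one enantiomer, by dearomatisation and methyl addition with no obvious handle for face control; six methyl ethers must be told apart.
- Comparison: the alternative is the better plan for building the phenanthrene skeleton quickly and on scale. It postpones the one hard problem, which the chosen key step solves while ring C is formed.

Key step: step 9

Remarks on the chemistry (assumptions):
- The target is drawn as the C9-keto/C10-methylene tautomer of the 8,9-dihydroxynaphthalene freed in the last step; this chelated keto form is assumed to be the resting form, reached by prototropy.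
- Ketone 1 is taken as a catalogue compound (otherwise one step from 3,5-dimethoxybenzonitrile and EtMgBr).
- In diene 14 the silyloxy carbon is the furan carbon bonded to C10a and the methyl-bearing carbon is the one bonded to C4a (positions 3 and 1 of naphtho[1,2-c]furan); only this orientation puts the lactone oxygen on C4.

## Route

Step 1
Reactants: 1 1-(3,5-dimethoxyphenyl)propan-1-one; 2 dimethyl succinate
Product: 3 (E)-4-(3,5-dimethoxyphenyl)-3-(methoxycarbonyl)hex-3-enoic acid (carried on together with its alkene isomers)
Conditions: t-BuOK (1.3 equiv), t-BuOH, 60 °C; 1 M HCl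
Reagents that add atoms: none
Why: Stobbe condensation: the succinate enolate adds to the ketone, the aldolate lactonises onto the distal ester and base-induced ring opening gives the half-ester, driven by carboxylate formation.

Step 2
Reactants: 3
Product: 5 1-ethyl-4-hydroxy-5,7-dimethoxy-2-naphthoic acid, via acetoxy naphthoate 4 (not isolated)
Conditions: Ac2O, NaOAc, 140 °C; then NaOH, MeOH/H2O (degassed), 70 °C; HCl to pH 2
Reagents that add atoms: sodium hydroxide, [Na+].[OH-] (oxygen of the carboxyl OH); acetic anhydride, CC(=O)OC(C)=O (acetyl group of 4 only, removed again)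
Why: The mixed anhydride acylates the aryl ring ortho to one methoxy and para to the other (intramolecular Friedel–Crafts acylation) and the naphthol is trapped as its acetate; the alkene isomers should interconvert through the dienolate of the mixed anhydride and drain through the cyclisable one. Saponification then frees the naphthol and the acid.

Step 3
Reactants: 5
Product: 6 5-hydroxy-6,8-dimethoxy-1-methylnaphtho[1,2-c]furan-3(1H)-one (racemic)
Conditions: DDQ (1.05 equiv), CH2Cl2, 0 °C → rt
Reagents that add atoms: none
Why: DDQ dehydrogenates the p-alkyl naphthol to the p-quinone methide and the neighbouring carboxylic acid adds 1,6 to the methide carbon, closing the lactone and restoring the naphthol (oxidative benzylic lactonisation). The ethyl CH2 is the only benzylic position para to the free hydroxyl; the racemic centre is erased in step 8.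

Step 4
Reactants: 6
Product: 7 5,6-dihydroxy-8-methoxy-1-methylnaphtho[1,2-c]furan-3(1H)-one (racemic)
Conditions: BBr3 (1.3 equiv), CH2Cl2, −78 → −10 °C; H2O
Reagents that add atoms: none
Why: The naphthol forms an aryloxy-dibromoborane that chelates the peri methoxy oxygen in a six-membered ring, and bromide removes that methyl group (chelation-assisted ether cleavage). The remote methoxy group has no such assistance and should survive at low temperature.

Step 5
Reactants: 7
Product: 8 5,6-bis(benzyloxy)-8-methoxy-1-methylnaphtho[1,2-c]furan-3(1H)-one (racemic)
Conditions: BnBr (2.5 equiv), K2CO3, DMF, 50 °C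
Reagents that add atoms: benzyl bromide, BrCc1ccccc1
Why: Williamson etherification of both phenols; K2CO3 is too weak to deprotonate the lactone C–H.

Step 6
Reactants: 9 methyl 2-methoxyacrylate
Product: 10 lithium 2-methoxyacrylate
Conditions: LiOH·H2O (1.0 equiv), THF/H2O, 0 °C → rt; freeze-dry
Reagents that add atoms: lithium hydroxide, [Li+].[OH-]
Why: Ester saponification; the salt is kept because the free enol-ether acid is labile to aqueous acid.

Step 7
Reactants: 10; 11 oxazolidin-2-one
Product: 13 3-(2-methoxyacryloyl)oxazolidin-2-one, via mixed pivalic anhydride 12 (not isolated)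
Conditions: t-BuCOCl, THF, −20 °C; then 11, LiCl, Et3N, −20 °C → rt
Reagents that add atoms: pivaloyl chloride, CC(C)(C)C(Cl)=O (pivaloyl group of 12 only, lost again)
Why: N-Acylation through the mixed anhydride; the lithium-activated oxazolidinone attacks the less hindered acyl carbon.

Step 8
Reactants: 8
Product: 14 5,6-bis(benzyloxy)-3-(tert-butyldimethylsilyloxy)-8-methoxy-1-methylnaphtho[1,2-c]furan
Conditions: LiN(SiMe3)2 (1.1 equiv), THF, −78 °C; TBSOTf (1.1 equiv), −78 → 0 °C; evaporate, pentane, filter under Ar, use at once
Reagents that add atoms: tert-butyldimethylsilyl triflate, CC(C)(C)[Si](C)(C)OS(=O)(=O)C(F)(F)F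
Why: The lactone C–H (C4–H in target numbering; benzylic, next to oxygen, vinylogous to the carbonyl) is removed and the enolate is silylated on oxygen, which turns the lactone into the aromatic furan. Amine and lithium salts are removed because they would poison the Lewis acid of step 9.

Step 9
Reactants: 14; 13
Product: 16 (2R,4S)-8,9-bis(benzyloxy)-4-hydroxy-2,6-dimethoxy-4-methyl-2-(2-oxooxazolidine-3-carbonyl)-3,4-dihydrophenanthren-1(2H)-one, via bridged silyl ketal adduct 15 (not isolated)
Conditions: Cu(OTf)2 (10 mol%), (S,S)-t-Bu-box (11 mol%), 4 Å MS, CH2Cl2, −78 → −40 °C; then HF·pyridine, pyridine, THF, −40 → 0 °C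
Reagents that add atoms: none
Why: Proposed new method: the imide should bind the divalent copper centre of Cu(OTf)2/(S,S)-t-Bu-box through both carbonyls as a square-planar s-cis chelate, which lowers the alkene LUMO and leaves its Cα Re face open; the closest known reaction types are the copper bis(oxazoline)-catalysed Diels–Alder reactions of furan and cyclopentadiene with N-acryloyl oxazolidinones and the thermal Diels–Alder reactions of phthalide-derived 1-silyloxyisobenzofurans, so only their combination is new. The silyl ketene acetal of 14 makes the methyl-bearing furan carbon (future C4) the nucleophilic terminus, which bonds to the CH2 of the dienophile (C3–C4) in a concerted but strongly asynchronous [4+2] addition, while the silyloxy carbon closes onto the methoxy-bearing carbon (C1–C2); regaining the naphthalene sextet pays for the quaternary bay-region centre. Ring C is closed as a six-membered carbocycle by this intermolecular [4+2] cycloaddition, both bonds forming in one step, and the oxygen bridge of 15 is only transient. C2 is set by the ligand, which shields the Cα Si face of the chelated dienophile; C4 is set indirectly by the endo arrangement (chelated acyl group under the naphthalene), which ties the face of the planar diene to that of the dienophile and leads to the (2R,4S) adduct. The step needs regio-, endo/exo and face selectivity: the silyloxy donor fixes the first, secondary overlap and the bulk of the metal-bound acyl group the second, the ligand the third. Because C2 is removed later, any exo adduct would end as the C4 antipode and has to be separated at the stage of 16. HF·pyridine removes silicon and the bridge opens on the C1 side, pushed by the hemiketal oxygen, so the former lactone oxygen stays on C4 and the C4–O bond is never ionised; basic fluoride is avoided because a C4 alkoxide could add back to C1 and cleave C1–C2.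

Step 10
Reactants: 16
Product: 19 (4S)-8,9-bis(benzyloxy)-4-hydroxy-2,6-dimethoxy-4-methyl-3,4-dihydrophenanthren-1(2H)-one (C2 epimers), via peroxy acid 17 (not isolated), via β-keto acid 18 (not isolated)
Conditions: LiOH·H2O (2 equiv), 30% H2O2 (6 equiv), THF/H2O, 0 °C; Na2SO3; 1 M HCl to pH 4, 35 °C
Reagents that add atoms: hydrogen peroxide, OO (peroxy oxygens of 17 only; one stays in 18 and is lost as CO2)
Why: Hydroperoxide attacks the exocyclic imide carbonyl selectively, sulfite reduces the peroxy acid, and the β-keto acid decarboxylates through the usual six-membered transition state. The peroxide medium is too weakly basic to generate the C4 alkoxide; C2 becomes a mixture, which does not matter.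

Step 11
Reactants: 19
Product: 22 (4S)-8,9-bis(benzyloxy)-4-hydroxy-2,6-dimethoxy-4-methylphenanthren-1(4H)-one, via bis-silyl enol ether 20 (not isolated), via silyl ether enone 21 (not isolated)
Conditions: LiN(SiMe3)2 (2.5 equiv), Me3SiCl, THF, −78 → 0 °C; Pd(OAc)2 (1.1 equiv), MeCN, rt; K2CO3 (cat.), MeOH, 0 °C
Reagents that add atoms: chlorotrimethylsilane, C[Si](C)(C)Cl (silyl groups of 20 and 21 only, removed again)
Why: Saegusa–Ito oxidation: divalent palladium takes the silyl enol ether to a palladium enolate at C2 and β-hydride loss from C3 gives the enone. Only C2 can enolise, and base-mediated silylation avoids any Lewis acid at the ionisable C4 oxygen.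

Step 12
Reactants: 22; 23 4,4-diethoxybutan-1-amine
Product: 25 (4R)-8,9-bis(benzyloxy)-3-[(4,4-diethoxybutyl)amino]-4-hydroxy-2,6-dimethoxy-4-methylphenanthren-1(4H)-one, via β-amino ketone 24 (not isolated)
Conditions: 23 (3 equiv), MeOH, 40 °C; then Cu(OAc)2 (20 mol%), O2 (1 atm), 40 °C
Reagents that add atoms: none
Why: Aza-Michael addition to C3 followed by copper-catalysed aerobic dehydrogenation of the β-amino ketone (oxidative amination); formation of the push–pull vinylogous amide pulls the reversible addition forward. C4 is untouched; its descriptor changes to R only because C3 now outranks C4a.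

Step 13
Reactants: 25
Product: 28 target, (4R,2'S)-configured N,O-acetal (CNP0528850.1), via diol acetal 26 (not isolated), via amino aldehyde 27 (not isolated)
Conditions: H2 (1 atm), 10% Pd/C, EtOAc/EtOH, rt; filter under Ar; then AcOH/H2O/THF (3:1:1), rt
Reagents that add atoms: water, O (carbonyl oxygen of 27 only, lost again on ring closure)
Why: Neutral hydrogenolysis removes both benzyl ethers before any benzylic aminal C–O bond exists; weak acid then unmasks the aldehyde, the vinylogous amide nitrogen closes the pyrrolidine, and the resulting iminium ion is captured by the C4 hydroxyl (5-membered N,O-acetal). The closure is reversible, so C2' should settle under control by C4 with the pyrrolidine CH2 anti to the C4 methyl, which is the (S) configuration; the freed 8,9-diol tautomerises to the C9 ketone. Acetic acid is too weak to ionise C4–O.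

## Compound list

1 | 1-(3,5-dimethoxyphenyl)propan-1-one | CCC(=O)c1cc(OC)cc(OC)c1 | starting material
2 | dimethyl succinate | COC(=O)CCC(=O)OC | starting material
3 | (E)-4-(3,5-dimethoxyphenyl)-3-(methoxycarbonyl)hex-3-enoic acid | CC/C(c1cc(OC)cc(OC)c1)=C(\C(=O)OC)CC(=O)O | intermediate
4 | methyl 4-acetoxy-1-ethyl-5,7-dimethoxy-2-naphthoate | CCc1c(C(=O)OC)cc(OC(C)=O)c2c(OC)cc(OC)cc12 | intermediate (not isolated)
5 | 1-ethyl-4-hydroxy-5,7-dimethoxy-2-naphthoic acid | CCc1c(C(=O)O)cc(O)c2c(OC)cc(OC)cc12 | intermediate
6 | 5-hydroxy-6,8-dimethoxy-1-methylnaphtho[1,2-c]furan-3(1H)-one (racemic) | CC1OC(=O)c2cc(O)c3c(OC)cc(OC)cc3c12 | intermediate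
7 | 5,6-dihydroxy-8-methoxy-1-methylnaphtho[1,2-c]furan-3(1H)-one (racemic) | CC1OC(=O)c2cc(O)c3c(O)cc(OC)cc3c12 | intermediate
8 | 5,6-bis(benzyloxy)-8-methoxy-1-methylnaphtho[1,2-c]furan-3(1H)-one (racemic) | CC1OC(=O)c2cc(OCc3ccccc3)c3c(OCc4ccccc4)cc(OC)cc3c12 | intermediate
9 | methyl 2-methoxyacrylate | C=C(OC)C(=O)OC | starting material
10 | lithium 2-methoxyacrylate | [Li+].[O-]C(=O)C(=C)OC | intermediate
11 | oxazolidin-2-one | O=C1NCCO1 | starting material
12 | 2-methoxyacrylic pivalic anhydride | C=C(OC)C(=O)OC(=O)C(C)(C)C | intermediate (not isolated)
13 | 3-(2-methoxyacryloyl)oxazolidin-2-one | C=C(OC)C(=O)N1CCOC1=O | intermediate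
14 | 5,6-bis(benzyloxy)-3-(tert-butyldimethylsilyloxy)-8-methoxy-1-methylnaphtho[1,2-c]furan | Cc1oc(O[Si](C)(C)C(C)(C)C)c2cc(OCc3ccccc3)c3c(OCc4ccccc4)cc(OC)cc3c12 | intermediate
15 | (1R,2R,4S) endo adduct: 1-silyloxy-1,4-epoxy-bridged tetrahydrophenanthrene with 2-OMe, 2-(2-oxooxazolidine-3-carbonyl), 4-Me | CO[C@]6(C(=O)N2CCOC2=O)C[C@]3(C)O[C@@]6(O[Si](C)(C)C(C)(C)C)c1cc(OCc2ccccc2)c2c(OCc4ccccc4)cc(OC)cc2c13 | intermediate (not isolated)
16 | (2R,4S)-8,9-bis(benzyloxy)-4-hydroxy-2,6-dimethoxy-4-methyl-2-(2-oxooxazolidine-3-carbonyl)-3,4-dihydrophenanthren-1(2H)-one | CO[C@]1(C(=O)N2CCOC2=O)C[C@](C)(O)c2c3cc(OC)cc(OCc4ccccc4)c3c(OCc3ccccc3)cc2C1=O | intermediate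
17 | 2-peroxycarboxylic acid from 16 | CO[C@]1(C(=O)OO)C[C@](C)(O)c2c3cc(OC)cc(OCc4ccccc4)c3c(OCc3ccccc3)cc2C1=O | intermediate (not isolated)
18 | 2-carboxylic acid (β-keto acid) | CO[C@]1(C(=O)O)C[C@](C)(O)c2c3cc(OC)cc(OCc4ccccc4)c3c(OCc3ccccc3)cc2C1=O | intermediate (not isolated)
19 | (4S)-8,9-bis(benzyloxy)-4-hydroxy-2,6-dimethoxy-4-methyl-3,4-dihydrophenanthren-1(2H)-one (C2 epimers) | COC1C[C@](C)(O)c2c3cc(OC)cc(OCc4ccccc4)c3c(OCc3ccccc3)cc2C1=O | intermediate
20 | (4S)-8,9-bis(benzyloxy)-2,6-dimethoxy-4-methyl-1,4-bis(trimethylsilyloxy)-3,4-dihydrophenanthrene | C1[C@](C)(O[Si](C)(C)C)c2c3cc(OC)cc(OCc4ccccc4)c3c(OCc3ccccc3)cc2C(O[Si](C)(C)C)=C1OC | intermediate (not isolated)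
21 | (4S)-8,9-bis(benzyloxy)-2,6-dimethoxy-4-methyl-4-(trimethylsilyloxy)phenanthren-1(4H)-one | COC1=C[C@](C)(O[Si](C)(C)C)c2c3cc(OC)cc(OCc4ccccc4)c3c(OCc3ccccc3)cc2C1=O | intermediate (not isolated)
22 | (4S)-8,9-bis(benzyloxy)-4-hydroxy-2,6-dimethoxy-4-methylphenanthren-1(4H)-one | COC1=C[C@](C)(O)c2c3cc(OC)cc(OCc4ccccc4)c3c(OCc3ccccc3)cc2C1=O | intermediate
23 | 4,4-diethoxybutan-1-amine (4-aminobutanal diethyl acetal) | CCOC(CCCN)OCC | starting material
24 | 3-[(4,4-diethoxybutyl)amino]-2,3-dihydro derivative of 22 (mixture at C2 and C3) | COC1C(NCCCC(OCC)OCC)[C@](C)(O)c2c3cc(OC)cc(OCc4ccccc4)c3c(OCc3ccccc3)cc2C1=O | intermediate (not isolated)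
25 | (4R)-8,9-bis(benzyloxy)-3-[(4,4-diethoxybutyl)amino]-4-hydroxy-2,6-dimethoxy-4-methylphenanthren-1(4H)-one | COC1=C(NCCCC(OCC)OCC)[C@](C)(O)c2c3cc(OC)cc(OCc4ccccc4)c3c(OCc3ccccc3)cc2C1=O | intermediate
26 | (4R)-3-[(4,4-diethoxybutyl)amino]-4,8,9-trihydroxy-2,6-dimethoxy-4-methylphenanthren-1(4H)-one | COC1=C(NCCCC(OCC)OCC)[C@](C)(O)c2c3cc(OC)cc(O)c3c(O)cc2C1=O | intermediate (not isolated)
27 | (4R)-4-[(4,8,9-trihydroxy-2,6-dimethoxy-4-methyl-1-oxo-1,4-dihydrophenanthren-3-yl)amino]butanal | COC1=C(NCCCC=O)[C@](C)(O)c2c3cc(OC)cc(O)c3c(O)cc2C1=O | intermediate (not isolated)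
28 | target CNP0528850.1, (4R,2'S) | COC1=C2N3CCC[C@@H]3O[C@]2(C)C2=C(CC(=O)c3c(O)cc(OC)cc32)C1=O | target

## Step count and least certain steps

Total: 13 steps. Longest linear sequence: 11 steps (1–5, then 8–13); the dienophile branch (6, 7) joins at step 9.

Step 9 (key step). Three things may go wrong.
- The addition may run stepwise (Mukaiyama–Michael with silyl transfer) and stall at the open-chain lactone adduct without closing ring C.
- Face and endo/exo discrimination may be poor, because the α-methoxy group can disturb the s-cis chelate or compete for the metal; after loss of C2 this would show as erosion of enantiopurity at C4.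
- Divalent copper or adventitious acid may oxidise or protodesilylate the electron-rich diene.

Fallback, known chemistry throughout: stereocontrol is moved from a catalyst to a covalently bound auxiliary and secured by separation of diastereomers. Salt 10 is acylated as in step 7 onto 4-benzyloxazolidin-2-one, of the appropriate hand for the (2R,4S) adduct, to give 4-benzyl-3-(2-methoxyacryloyl)oxazolidin-2-one F1. Diene 14 and F1 undergo the uncatalysed cycloaddition (toluene, rt to 60 °C) followed by HF·pyridine. The (2R,4S) diastereomer of the auxiliary-bearing hydroxy ketone F2 is isolated by chromatography. The conditions of step 10 then cleave auxiliary and carboxyl, and the route is rejoined at 19.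

Step 12. The aza-Michael equilibrium at C3 may be unfavourable (hindered β-carbon beside quaternary C4, enone deactivated by the α-methoxy group), and the aerobic oxidation may attack the amine or the naphthalene instead. Fallback from 22: thiophenol/Et3N adds to C3 to give the 3-(phenylthio) ketone F9. N-Chlorosuccinimide then Et3N (chlorination at sulfur-bearing carbon, loss of HCl) gives the 3-(phenylthio) enone F10. Addition–elimination with 23 in warm MeOH then returns to 25.

Step 3. Over-oxidation of the product lactone (a second hydride loss at C4) or oxidative coupling of the naphthol may compete with clean quinone methide capture. Fallback from 5, anionic instead of oxidative: BBr3 gives the diol acid 1-ethyl-4,5-dihydroxy-7-methoxy-2-naphthoic acid F6. Exhaustive benzylation (BnBr, K2CO3) gives benzyl 4,5-bis(benzyloxy)-1-ethyl-7-methoxy-2-naphthoate F7. Lateral deprotonation of the ethyl CH2 with LiN(i-Pr)2 (THF, −78 °C) and hydroxylation with 2-(phenylsulfonyl)-3-phenyloxaziridine gives the benzylic alkoxide, which lactonises onto the ester and rejoins the route at 8.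

Step 2. The ketone-derived half-ester is an isomer mixture; if interconversion is slow, non-productive alkene geometry limits ring closure. Fallback from 2, fixing the geometry by cross-coupling: enolisation of 2 (LiN(i-Pr)2, −78 °C) and C-acylation with 1-propanoylimidazole gives dimethyl 2-propanoylsuccinate F3. Triflation under non-chelating conditions (Tf2O, aqueous Me4NOH, toluene) gives the (E)-enol triflate dimethyl (E)-2-[1-(trifluoromethylsulfonyloxy)propylidene]succinate F4. Suzuki coupling with 3,5-dimethoxyphenylboronic acid (Pd(PPh3)4, K3PO4) gives dimethyl (E)-2-[1-(3,5-dimethoxyphenyl)propylidene]succinate F5 with retention. One equivalent of LiOH hydrolyses the unconjugated ester and gives 3 as the single cyclisable isomer.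

Step 10. A C4 alkoxide may add to the C1 ketone and open C1–C2 (retro-Claisen), or hydroperoxide may attack the ketone instead of the imide. Fallback from 15 (isolated for this purpose by a non-acidic work-up), inverting the order so that C1 stays masked and C4 carries no free hydroxyl: LiOH/H2O2 cleaves the imide of 15 to the bridged silyl ketal carboxylic acid F8. HF·pyridine then opens the bridge to 18, which loses CO2 and rejoins the route at 19.

## Further compounds

F1 | step 9 | 4-benzyl-3-(2-methoxyacryloyl)oxazolidin-2-one (one enantiomer; hand of the auxiliary not drawn here or in F2) | C=C(OC)C(=O)N1C(Cc2ccccc2)COC1=O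
F2 | step 9 | (2R,4S)-8,9-bis(benzyloxy)-2-(4-benzyl-2-oxooxazolidine-3-carbonyl)-4-hydroxy-2,6-dimethoxy-4-methyl-3,4-dihydrophenanthren-1(2H)-one | CO[C@]1(C(=O)N2C(Cc3ccccc3)COC2=O)C[C@](C)(O)c2c3cc(OC)cc(OCc4ccccc4)c3c(OCc3ccccc3)cc2C1=O
F3 | step 2 | dimethyl 2-propanoylsuccinate | CCC(=O)C(CC(=O)OC)C(=O)OC
F4 | step 2 | dimethyl (E)-2-[1-(trifluoromethylsulfonyloxy)propylidene]succinate | CC/C(OS(=O)(=O)C(F)(F)F)=C(\C(=O)OC)CC(=O)OC
F5 | step 2 | dimethyl (E)-2-[1-(3,5-dimethoxyphenyl)propylidene]succinate | CC/C(c1cc(OC)cc(OC)c1)=C(\C(=O)OC)CC(=O)OC
F6 | step 3 | 1-ethyl-4,5-dihydroxy-7-methoxy-2-naphthoic acid | CCc1c(C(=O)O)cc(O)c2c(O)cc(OC)cc12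
F7 | step 3 | benzyl 4,5-bis(benzyloxy)-1-ethyl-7-methoxy-2-naphthoate | CCc1c(C(=O)OCc2ccccc2)cc(OCc2ccccc2)c2c(OCc3ccccc3)cc(OC)cc12
F8 | step 10 | bridged silyl ketal 2-carboxylic acid (imide of 15 replaced by CO2H) | CO[C@]6(C(=O)O)C[C@]3(C)O[C@@]6(O[Si](C)(C)C(C)(C)C)c1cc(OCc2ccccc2)c2c(OCc4ccccc4)cc(OC)cc2c13
F9 | step 12 | (4R)-8,9-bis(benzyloxy)-4-hydroxy-2,6-dimethoxy-4-methyl-3-(phenylthio)-3,4-dihydrophenanthren-1(2H)-one | COC1C(Sc2ccccc2)[C@](C)(O)c2c3cc(OC)cc(OCc4ccccc4)c3c(OCc3ccccc3)cc2C1=O
F10 | step 12 | (4R)-8,9-bis(benzyloxy)-4-hydroxy-2,6-dimethoxy-4-methyl-3-(phenylthio)phenanthren-1(4H)-one | COC1=C(Sc2ccccc2)[C@](C)(O)c2c3cc(OC)cc(OCc4ccccc4)c3c(OCc3ccccc3)cc2C1=O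
A1 | alternative 1 | trans 4a-aryl-10a-(tert-butoxycarbonylmethyl) tricyclic enaminone | COC1=C2N3CCC[C@@H]3O[C@]2(C)[C@H](c2cc(OC)cc(OC)c2)[C@@H](CC(=O)OC(C)(C)C)C1=O
A2 | alternative 1 | tricyclic dienone (ring C with the N,O-acetal and a C4a=C10a enone) | COC1=C2N3CCC[C@@H]3O[C@]2(C)C=CC1=O
A3 | alternative 2 | target as its C8/C9 isopropylidene ketal | COC1=C2N3CCC[C@@H]3O[C@]2(C)c2c(cc3OC(C)(C)Oc4cc(OC)cc2c34)C1=O
A4 | alternative 2 | eight-membered N,O-ring precursor with a (Z) ring alkene | COC1=C2NC/C=C\CO[C@]2(C)c2c(cc3OC(C)(C)Oc4cc(OC)cc2c34)C1=O
A5 | alternative 3 | 1,2,3,4,6,8-hexamethoxyphenanthren-9-ol | COc1cc(OC)c2c(O)cc3c(OC)c(OC)c(OC)c(OC)c3c2c1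
A6 | alternative 3 | N,N-diethyl-2,4-dimethoxy-6-(2,3,4,5-tetramethoxy-6-methylphenyl)benzamide | CCN(CC)C(=O)c1c(OC)cc(OC)cc1-c1c(C)c(OC)c(OC)c(OC)c1OC
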